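**Assumption:** the target (6,7,8-trimethoxy-3-(3,4,5-trimethoxyphenyl)-4H-chromen-4-one) has no stereocentre and is achiral, so there is no enantiomer to control; transient stereocentres in the route are racemic and are erased before the end.

## Retrosynthetic overview

- The pyranone ring is the only ring made and is closed last (O1–C2), by acid cyclisation/elimination of an o-hydroxyphenyl α-aryl-β,β-dimethoxy ketone (13).
- That acetal comes from a 2'-benzyloxychalcone (10) by Tl(III)-mediated oxidative 1,2-aryl shift.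
- Chalcone 10 is made by Claisen–Schmidt aldol condensation of acetophenone 7 with 3,4,5-trimethoxybenzaldehyde 8; this C–C bond becomes C2–C3 of the isoflavone.
- Acetophenone 7 comes from 2,3,4-trimethoxybenzaldehyde 1 by Dakin oxidation, ortho-acetylation (Fries) and O-benzylation.

## Route

Step 1
Reactants: 1 2,3,4-trimethoxybenzaldehyde
Product: 3 2,3,4-trimethoxyphenol, via aryl formate 2 (not isolated)
Conditions: mCPBA (1.3 equiv), CH2Cl2, 0 °C → rt, 12 h; aq. Na2SO3/NaHCO3 wash; then MeOH, conc. HCl (cat.), rt, 1 h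
Reagents that add atoms: mCPBA (3-chloroperoxybenzoic acid), OOC(=O)c1cccc(Cl)c1
Why: Dakin-type Baeyer–Villiger oxidation, in which the electron-rich o,p-dimethoxy-substituted aryl group migrates in preference to H to give the formate, which is then methanolysed to the phenol.

Step 2
Reactants: 3 2,3,4-trimethoxyphenol
Product: 6 1-(2-hydroxy-3,4,5-trimethoxyphenyl)ethan-1-one, via aryl acetate 4 (not isolated), via difluoroboron chelate 5 (not isolated)
Conditions: Ac2O (1.2 equiv), BF3·OEt2 (3 equiv), AcOH, 90 °C, 3 h; then H2O, 60 °C, 30 min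
Reagents that add atoms: acetic anhydride, CC(=O)OC(C)=O
Why: O-acetylation followed by BF3-promoted Fries rearrangement; the para position is blocked by OMe, so the acetyl group goes to the only free ortho carbon, driven by the stable boron chelate of the o-hydroxy ketone, which water then hydrolyses.

Step 3
Reactants: 6 1-(2-hydroxy-3,4,5-trimethoxyphenyl)ethan-1-one
Product: 7 1-[2-(benzyloxy)-3,4,5-trimethoxyphenyl]ethan-1-one
Conditions: BnBr (1.3 equiv), K2CO3 (2 equiv), DMF, 60 °C, 12 h
Reagents that add atoms: benzyl bromide, BrCc1ccccc1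
Why: Williamson ether synthesis on the phenoxide, which masks the electron-rich phenol against Tl(III) oxidation and aurone/flavanone side reactions in the later steps.

Step 4
Reactants: 7 1-[2-(benzyloxy)-3,4,5-trimethoxyphenyl]ethan-1-one; 8 3,4,5-trimethoxybenzaldehyde
Product: 10 (2E)-1-[2-(benzyloxy)-3,4,5-trimethoxyphenyl]-3-(3,4,5-trimethoxyphenyl)prop-2-en-1-one, via aldol adduct 9 (not isolated)
Conditions: 8 (1.1 equiv), 50% aq. KOH (4 equiv), EtOH, rt, 24–48 h
Reagents that add atoms: none
Why: Claisen–Schmidt crossed aldol condensation between the methyl ketone enolate and a non-enolisable aldehyde, with E1cB dehydration of the β-hydroxy ketone giving the conjugated E-enone under thermodynamic control.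

Step 5
Reactants: 10 (2E)-1-[2-(benzyloxy)-3,4,5-trimethoxyphenyl]-3-(3,4,5-trimethoxyphenyl)prop-2-en-1-one
Product: 12 1-[2-(benzyloxy)-3,4,5-trimethoxyphenyl]-3,3-dimethoxy-2-(3,4,5-trimethoxyphenyl)propan-1-one, via oxythallation adduct 11 (not isolated)
Conditions: Tl(NO3)3·3H2O (1.2 equiv), MeOH–HC(OMe)3 (3:1), rt, 12 h; then aq. Na2SO3/NaHCO3, filter
Reagents that add atoms: methanol, CO
Why: McKillop–Taylor oxidative rearrangement, in which methoxythallation places OMe on the benzylic carbon and the p-methoxy-activated aryl group then shifts 1,2 to the α-carbon with loss of Tl(I), the oxocarbenium ion being trapped by methanol as the dimethyl acetal (the new α-stereocentre is racemic and is removed in step 7).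

Step 6
Reactants: 12 1-[2-(benzyloxy)-3,4,5-trimethoxyphenyl]-3,3-dimethoxy-2-(3,4,5-trimethoxyphenyl)propan-1-one
Product: 13 1-(2-hydroxy-3,4,5-trimethoxyphenyl)-3,3-dimethoxy-2-(3,4,5-trimethoxyphenyl)propan-1-one
Conditions: H2 (1 atm), 10% Pd/C, EtOAc–MeOH (1:1), rt, 3 h; filter through Celite, concentrate, use crude
Reagents that add atoms: none
Why: catalytic hydrogenolysis cleaves the aryl benzyl ether under neutral conditions, which leave the aryl ketone, the acetal and the methyl ethers untouched.

Step 7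
Reactants: 13 1-(2-hydroxy-3,4,5-trimethoxyphenyl)-3,3-dimethoxy-2-(3,4,5-trimethoxyphenyl)propan-1-one
Product: 15 6,7,8-trimethoxy-3-(3,4,5-trimethoxyphenyl)-4H-chromen-4-one, via 2-methoxyisoflavanone 14 (not isolated)
Conditions: 10% aq. HCl–MeOH (1:10), reflux, 2 h
Reagents that add atoms: none
Why: acid-catalysed transacetalisation closes the pyranone ring by attack of the phenol on the oxocarbenium ion, and elimination of methanol from the cyclic mixed acetal gives the conjugated chromen-4-one, removing the remaining sp3 centres.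

## Compound list

1 | 2,3,4-trimethoxybenzaldehyde | COc1ccc(C=O)c(OC)c1OC | starting material
2 | 2,3,4-trimethoxyphenyl formate | COc1ccc(OC=O)c(OC)c1OC | intermediate (not isolated)
3 | 2,3,4-trimethoxyphenol | COc1ccc(O)c(OC)c1OC | intermediate
4 | 2,3,4-trimethoxyphenyl acetate | COc1ccc(OC(C)=O)c(OC)c1OC | intermediate (not isolated)
5 | difluoroboron O,O-chelate of ketone 6 (2,2-difluoro-6,7,8-trimethoxy-4-methyl-1,3,2-benzodioxaborinine, zwitterionic) | CC1=[O+][B-](F)(F)Oc2c1cc(OC)c(OC)c2OC | intermediate (not isolated)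
6 | 1-(2-hydroxy-3,4,5-trimethoxyphenyl)ethan-1-one | CC(=O)c1cc(OC)c(OC)c(OC)c1O | intermediate
7 | 1-[2-(benzyloxy)-3,4,5-trimethoxyphenyl]ethan-1-one | CC(=O)c1cc(OC)c(OC)c(OC)c1OCc1ccccc1 | intermediate
8 | 3,4,5-trimethoxybenzaldehyde | COc1cc(C=O)cc(OC)c1OC | starting material
9 | 1-[2-(benzyloxy)-3,4,5-trimethoxyphenyl]-3-hydroxy-3-(3,4,5-trimethoxyphenyl)propan-1-one (racemic) | COc1cc(cc(OC)c1OC)C(O)CC(=O)c1cc(OC)c(OC)c(OC)c1OCc1ccccc1 | intermediate (not isolated)
10 | (2E)-1-[2-(benzyloxy)-3,4,5-trimethoxyphenyl]-3-(3,4,5-trimethoxyphenyl)prop-2-en-1-one | COc1cc(/C=C/C(=O)c2cc(OC)c(OC)c(OC)c2OCc2ccccc2)cc(OC)c1OC | intermediate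
11 | 1-[2-(benzyloxy)-3,4,5-trimethoxyphenyl]-2-(dinitratothallio)-3-methoxy-3-(3,4,5-trimethoxyphenyl)propan-1-one (racemic) | COc1cc(cc(OC)c1OC)C(OC)C([Tl](O[N+](=O)[O-])O[N+](=O)[O-])C(=O)c1cc(OC)c(OC)c(OC)c1OCc1ccccc1 | intermediate (not isolated)
12 | 1-[2-(benzyloxy)-3,4,5-trimethoxyphenyl]-3,3-dimethoxy-2-(3,4,5-trimethoxyphenyl)propan-1-one (racemic) | COC(OC)C(c1cc(OC)c(OC)c(OC)c1)C(=O)c1cc(OC)c(OC)c(OC)c1OCc1ccccc1 | intermediate
13 | 1-(2-hydroxy-3,4,5-trimethoxyphenyl)-3,3-dimethoxy-2-(3,4,5-trimethoxyphenyl)propan-1-one (racemic) | COC(OC)C(c1cc(OC)c(OC)c(OC)c1)C(=O)c1cc(OC)c(OC)c(OC)c1O | intermediate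
14 | 2,6,7,8-tetramethoxy-3-(3,4,5-trimethoxyphenyl)chroman-4-one (racemic diastereomer mixture) | COC1Oc2c(OC)c(OC)c(OC)cc2C(=O)C1c1cc(OC)c(OC)c(OC)c1 | intermediate (not isolated)
15 | 6,7,8-trimethoxy-3-(3,4,5-trimethoxyphenyl)-4H-chromen-4-one | COc1cc(-c2coc3c(OC)c(OC)c(OC)cc3c2=O)cc(OC)c1OC | target

## Summary

Total step count: 7. Longest linear sequence: 7 steps (1 → 15); aldehyde 8 enters at step 4.

Steps most likely to fail, with fallbacks:

**Step 5 (Tl(III) oxidative aryl shift).** The 3,4,5-trimethoxyphenyl group migrates only moderately well, and Tl(III) can attack the electron-rich rings. The fallback sets out from 10 and comes back at 15. Chalcone 10 is epoxidised by the Weitz–Scheffer method (30% H2O2, NaOH, MeOH–THF, 0 °C → rt) to the racemic trans-chalcone epoxide F1. BF3·OEt2 (cat.) in CH2Cl2 at 0 °C opens it at the benzylic carbon and induces a 1,2-aroyl shift to the α-formyl deoxybenzoin F2. Hydrogenolysis (H2, Pd/C, EtOAc) removes the benzyl group and the product closes to the 2-hydroxyisoflavanone F3, which loses water on warming with cat. TsOH in toluene to give 15.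

**Step 2 (Fries acetylation).** Acylation at the other free ring position or partial demethylation could compete. The fallback sets out from 3 and comes back at 6. Phenol 3 is methylated (MeI, K2CO3, acetone, reflux) to the C2-symmetric 1,2,3,4-tetramethoxybenzene F4, whose two free positions are equivalent. Friedel–Crafts acetylation (Ac2O, cat. Sc(OTf)3, MeNO2, 50 °C) gives 1-(2,3,4,5-tetramethoxyphenyl)ethan-1-one F5. BCl3 (CH2Cl2, −78 → 0 °C, then water) removes only the methyl ether ortho to the carbonyl, through chelation, to give 6.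

**Step 6 (hydrogenolysis).** Thallium residues from step 5 can poison palladium, and the hindered ether may react slowly. The fallback sets out from 12 and comes back at 14, making no compound outside the list (F0). Treating 12 with BCl3 (3 equiv) and pentamethylbenzene (3 equiv) in CH2Cl2 at −78 °C cleaves the benzyl ether by Lewis-acid dealkylation, the scavenger trapping the benzyl cation, and ionises the acetal so that the freed phenol closes the ring to 14 after methanol quench. Brief reflux in the HCl–MeOH so generated carries 14 on to 15 as in step 7.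

## Further compounds

F1 | step 5 | [2-(benzyloxy)-3,4,5-trimethoxyphenyl][3-(3,4,5-trimethoxyphenyl)oxiran-2-yl]methanone (racemic trans; one enantiomer drawn) | COc1cc(cc(OC)c1OC)[C@H]1O[C@@H]1C(=O)c1cc(OC)c(OC)c(OC)c1OCc1ccccc1
F2 | step 5 | 3-[2-(benzyloxy)-3,4,5-trimethoxyphenyl]-3-oxo-2-(3,4,5-trimethoxyphenyl)propanal (racemic; enolised) | O=CC(c1cc(OC)c(OC)c(OC)c1)C(=O)c1cc(OC)c(OC)c(OC)c1OCc1ccccc1
F3 | step 5 | 2-hydroxy-6,7,8-trimethoxy-3-(3,4,5-trimethoxyphenyl)chroman-4-one (racemic diastereomer mixture) | OC1Oc2c(OC)c(OC)c(OC)cc2C(=O)C1c1cc(OC)c(OC)c(OC)c1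
F4 | step 2 | 1,2,3,4-tetramethoxybenzene | COc1ccc(OC)c(OC)c1OC
F5 | step 2 | 1-(2,3,4,5-tetramethoxyphenyl)ethan-1-one | CC(=O)c1cc(OC)c(OC)c(OC)c1OC
F0 | step 6 | none | none
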